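If target, once made, goes over to over-reaction product on its own clock, then the share of target among the two products should follow from how many target lifetimes fit into the run. Here starting material and second substrate compete, on the catalyst, for coupling partner.

| flask | starting material | coupling partner | second substrate | catalyst | temperature | remark | time |
|---|---|---|---|---|---|---|---|
| Saturday's | 0.40 M | 0.36 M | 0.80 M | 21 mM | 20 °C | run made earlier |  |
| Thursday's | 0.40 M | 0.36 M | 0.80 M | 46 mM | 53 °C | run made earlier |  |
| Sunday's | 0.40 M | 0.36 M | 1.2 M | 31 mM | 20 °C | run made earlier |  |
| elm | 0.40 M | 0.360 M | 0.800 M | 31 mM | 25 °C |  | 5.0 min |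
| oak | 0.40 M | 0.360 M | 0.800 M | 31 mM | 5 °C |  | 5.0 min |
| alder | 0.40 M | 0.360 M | 0.800 M | 31 mM | 45 °C |  | 5.0 min |
| maple | 0.40 M | 0.360 M | 0.800 M | 31 mM | 65 °C |  | 5.0 min |

Saturday's run (percent of the starting material charged)

| time / min | target / % | over-reaction product / % |
|---|---|---|
| 0.500 | 26.8 | 9.3 |
| 0.667 | 23.7 | 13.9 |
| 1.00 | 20.0 | 20.9 |
| 1.50 | 12.7 | 28.1 |
| 2.50 | 5.7 | 34.6 |
| 4.00 | 1.4 | 39.3 |
| 6.00 | 0.6 | 40.5 |

Thursday's run (percent of the starting material charged)

| time / s | target / % | over-reaction product / % |
|---|---|---|
| 12.0 | 0 | 41.5 |
| 25.0 | 1.3 | 41.7 |
| 40.0 | 0 | 41.3 |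
| 50.0 | 0.3 | 41.3 |
| 60.0 | 0 | 41.5 |
| 80.0 | 0 | 41.6 |
| 90.0 | 0 | 41.8 |

Sunday's run (percent of the starting material charged)

| time / min | target / % | over-reaction product / % |
|---|---|---|
| 0.500 | 22.3 | 10.4 |
| 1.50 | 8.7 | 22.6 |
| 3.00 | 2.6 | 29.5 |
| 4.00 | 0.7 | 30.5 |
| 6.00 | 0.1 | 32.0 |

(each reading ± 0.5 percentage points)

- candidate steps: target -> over-reaction product; starting material + coupling partner + catalyst -> catalyst + target; second substrate + coupling partner + catalyst -> catalyst + second product

- the best flask by share of target in all that became target or over-reaction product; "all alike" if 1.5 percentage points covers them all (elm / oak / alder / maple / all alike)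
- share of target in all that became target or over-reaction product, elm
- share of target in all that became target or over-reaction product, oak
- share of target in all that became target or over-reaction product, alder
- share of target in all that became target or over-reaction product, maple

Saturday's target falls from 12.7% at 1.50 min to 1.4% at 4.00 min. By the first of these times, target plus over-reaction product has reached nearly all of its last reading, so we read a first-order decay constant of 0.882 /min at 20 °C. Thursday's target reads 0% at 12.0 s. Taking that as under 1.3%, the target read at 25.0 s, out of 41.5% of product, gives a constant of at least 17.3 /min at 53 °C, and so an activation energy of at least 71.7 kJ/mol.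

Our number is the decay number N (a Damköhler number), the decay constant at the flask's temperature times the run time, and the share should be about exp(−N). Is one number enough? Saturday at 2.50 min gives 11.0% against a read 14.1%. Sunday at 1.50 min, with more second substrate, gives 26.6% against 27.8%. Saturday's read share is higher than exp(−N), and target formed after the start has not been decaying for the whole run, so we treat exp(−N) as a floor.

With the lowest allowed activation energy, oak has N of at most 0.902. Elm has at least 7.22, alder 44.5 and maple 221. We therefore expect oak to be best, with a share of at least 40.6%, and elm near 0.0732%.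

The forecast names oak, with 60% for oak, above our floor, 0.1% for elm, and 0% and 0% for alder and maple, adding “This is uncertain because Ea is only a lower bound.”

The flasks give oak as best: 52.4% in oak, 0.0446% in elm, 0% in alder and 0% in maple.

    target → over-reaction product (k = 0.0263 /s, Ea = 84.0 kJ/mol)
    starting material + coupling partner + catalyst → catalyst + target (k = 7.55 /M²/s, Ea = 41.0 kJ/mol)
    second substrate + coupling partner + catalyst → catalyst + second product (k = 4.15 /M²/s, Ea = 39.0 kJ/mol)
    (constants at 25 °C)

In oak at 0.214 min, the half-life of starting material by coupling is 0.92 min, shorter than the half-life of target by decay, 5.0 min, and that second half-life makes oak's decay number 0.690, under our bound of 0.902. A neighbour of oak with 1.4 M of coupling partner, 3.50 equiv, keeps oak's temperature and time and so the same bound of 0.902 with its floor of 40.6%, and its share, 52.4%, stands above that floor.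

The runs stem from a simulated flask with constants of no real substance; scatter was added.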